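## Analysis of the target

Numbering used throughout: C1 is the carboxyl carbon and C17 the carbon that bears the phenyl ring.

- The target 20 is a C17 acid chain capped by phenyl. C3 and C5 are bridged by an O–O unit, giving a single five-membered 1,2-dioxolane (ring atoms C3, C4, C5 and two oxygens).
- Both peroxide-bearing carbons are fully substituted. C3 carries a methyl group and the C2–C1 acetic acid arm. C5 carries a methyl group and C6, which leads through the methyl-bearing C7, six methylenes (C8–C13) and a (14E,16E)-diene to the phenyl group.
- There are three stereocentres: C3 (S), C5 (R) and C7 (R). The two ring methyls are trans, so the acetic acid arm is cis to the C5 methyl.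
- C7 is separated from C5 by the C6 methylene. This acyclic 1,3-relationship next to a quaternary centre gives no reliable relay of stereochemical information in either direction.
- Sensitive groups: the O–O bond (reducing agents, low-valent metals, radicals); the carboxyl group β to the C3 peroxide oxygen (base can open the ring by retro-oxa-Michael elimination); the phenyl diene (acid, electrophiles, ozone, light).
- The difficulty is that two hydrogen-free, oxygen-bearing quaternary carbons must be made together with the peroxide, with no directing group nearby, early enough to precede the diene and robust enough to survive the rest.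
- The strategy rests on one reading of the ring. C3, with its methyl and two-carbon arm, is a masked methyl ketone whose peroxycarbenium form supplies C3–O–O. C4–C5, with the C5 methyl, is the isopropenyl end of a chain that already holds C6 and C7.

## Retrosynthetic reasoning

**C14=C15 and the carboxyl group.** Acid 20 is taken back to methyl ester 19, and the C14=C15 bond is cut to give aldehyde 17 and cinnamyl phosphonate 18. The diene goes first because it is the group least able to survive the cation and ozone chemistry needed earlier. Cutting at C14=C15 rather than C16=C17 keeps the styryl double bond, with its geometry, inside a stable reagent and leaves the ring fragment as a plain saturated aldehyde. The forward olefination must form one E double bond without enolising the β-peroxy ester, and the final hydrolysis must spare the ring.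

**The two chain termini.** Aldehyde 17 goes back through alcohol 16, silyl ether 15, acid 14 (via aldehyde 13) and alcohol 12 to acetate 11. No skeletal bond is cut; only the oxidation levels of C1 and C14 change. The two primary oxygen functions are told apart by an acetate on the C1 side and a tert-butyldiphenylsilyl ether on the C14 side. Both tolerate a strong Lewis acid at low temperature and are removed independently. C1 is raised to the ester before C14 is unmasked, so the diene is exposed to only two steps.

**C3–C4 and C5–O (key disconnection).** The ring of 11 is opened at C3–C4 and C5–O, dividing it into the C3–O–O unit of silylperoxy ketal 10 and the C4=C5 unit of alkene 7. Cutting here, rather than at O–O or at one C–O bond, avoids carrying a tertiary hydroperoxide through an open-chain sequence. It brings the peroxide in as a stable silyl peroxyketal, and both ring methyls are native to the fragments. The gain is convergence: the ring, two skeletal bonds and both quaternary centres in one operation. The forward reaction must ionise 10, form C3–C4 through the CH2 terminus of 7, and close O–C5 without touching the silyl ether, the acetate or C7. It cannot be expected to control C3 or C5, so the price is a separation.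

**The peroxide fragment.** Ketal 10 is cut at O–Si to hydroperoxide 9, and 9 at C3 to the C=C bond of isoprenyl acetate 8. Oxidative cleavage of this 1,1-disubstituted alkene in an alcohol solvent traps the ketone oxide as 9. The C3 methyl, C2 and the protected C1 oxygen all come from a purchasable five-carbon ester in two steps.

**The alkene fragment.** Alkene 7 is cut at C4=C5 to methyl ketone 6 (methylenation). Ketone 6 is cut at the C7–CH3 bond to enone 5 (asymmetric conjugate methylation, the only step that sets absolute configuration). Enone 5 is cut at C6=C7 to aldehyde 3 and ylide 4, and 3 goes back through monosilyl ether 2 to diol 1. C7 is set β to a carbonyl, where it cannot epimerise, and C8–C14 come from a symmetrical diol.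

## Alternatives that were turned down

**Alternative 1:** The ring is opened only at O–C5.
- Key step: the open-chain tertiary hydroperoxide A2, with an exocyclic methylene at C5, is treated with an electrophilic iodine source. The hydroperoxide oxygen attacks the tertiary end of the iodonium ion in a 5-exo closure to give iodomethyl dioxolane A1. The C–I bond must then be reduced to the C5 methyl.
- For: the closure is regiochemically secure and mild. C3 is already a stereocentre in A2, so enantiopure A2 would give only two C5 epimers instead of four isomers. On that point it is stronger than the chosen route.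
- Against: A2 is a tertiary β-hydroperoxy ester with no direct enantioselective entry, and it can lose the peroxide by retro-addition. The C5 alkene face is three atoms from C3 and should be attacked with little preference. Deiodination is the real obstacle: a radical reduction makes a primary radical β to the O–O bond, which is set up to collapse to an epoxide with peroxide cleavage. Hydride displacement at this neopentyl-type carbon is slow and threatens ester and peroxide.
- Comparison: the chosen route carries the C5 methyl in alkene 7 from the start, needs no halogen, and forms the ring in one step from fragments of five and two steps. It gives up the preset C3 centre.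

**Alternative 2:** Both C–O bonds are cut and C3 is joined to C5, giving vinylcyclopropane A4.
- Key step: a thiyl radical adds to the vinyl group and the cyclopropylcarbinyl radical opens to the tertiary C5 radical. Dioxygen is captured, and the peroxyl radical closes 5-exo onto the new alkene at C3 with loss of the thiyl radical, giving vinyl dioxolane A3.
- For: neutral conditions, dioxygen as the peroxide source, and a vinyl handle at C3.
- Against: A4 has two adjacent quaternary ring carbons and would need a vinylcarbene-type cyclopropanation of alkene 7 or a longer sequence. All configurational information at C3 and C5 is erased (C5 passes through a planar radical, C3 through an alkene), so the same four isomers result. The tertiary peroxyl radical can abstract the C7 hydrogen through a six-membered transition state, which puts C7 at risk. Turning vinyl into the acetic acid arm costs a hydroboration and two oxidations.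
- Comparison: equal in stereocontrol (none), weaker in step economy and in the safety of C7. The chosen route uses ionic chemistry that leaves C7 alone and delivers the two-carbon arm already oxygenated.

**Alternative 3:** Only O–C3 is cut.
- Key step: hydroperoxy oxetane A6 has C3 as the quaternary carbon of a 2-methyloxetane of opposite configuration and a hydroperoxide at C5. A silyl triflate activates the oxetane; backside attack of the hydroperoxide closes the dioxolane with inversion and releases the hydroxyethyl arm. The product A5 is the same compound as alcohol 12.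
- For, and here it is stronger than the chosen route: the closure is stereospecific, so an enantiopure oxetane fixes C3 absolutely. The only isomer to remove is the C5 epimer, which differs as cis versus trans on the ring and should separate on silica. A5 also enters the end game one step later than 11.
- Against: A6 is a long linear target. It needs an enantioenriched 2,2-disubstituted oxetane (asymmetric epoxidation, reductive opening, cyclisation), chain assembly with C7, and a tertiary hydroperoxide at C5. Known methods for that hydroperoxide (cobalt-catalysed hydroperoxysilylation through a planar radical) give no facial control, so half of an advanced intermediate is still lost. Substitution with inversion at a fully substituted carbon competes with ionisation, which would erode C3. Oxetane and hydroperoxide must be carried together under acid.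
- Comparison: the chosen route trades the control at C3 for convergence. The ring is in hand after eight steps in total, five in the longest line, from purchasable materials. The cost is a statistical mixture and a chiral-phase separation.

Key step: step 8

Assumption: in step 4 the Josiphos enantiomer is used that delivers methyl to the enone face giving the (4R)-ketone 6; both enantiomers of the ligand are sold, so the sense can be corrected on the first batch.

## Route

Step 1
Reactants: 1 octane-1,8-diol
Product: 2 8-[(tert-butyldiphenylsilyl)oxy]octan-1-ol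
Conditions: NaH (1.0 equiv), THF, 0 °C to rt; then t-BuPh2SiCl (1.0 equiv), rt
Reagents that add atoms: tert-butyl(chloro)diphenylsilane, CC(C)(C)[Si](Cl)(c1ccccc1)c1ccccc1
Why: O-Silylation of the monoalkoxide of a symmetrical diol should give mainly the monosilyl ether; the bulky, Lewis-acid-stable tert-butyldiphenylsilyl group is chosen because it has to survive SnCl4 in step 8.

Step 2
Reactants: 2 8-[(tert-butyldiphenylsilyl)oxy]octan-1-ol
Product: 3 8-[(tert-butyldiphenylsilyl)oxy]octanal
Conditions: TEMPO (10 mol %), PhI(OAc)2 (1.1 equiv), CH2Cl2, rt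
Reagents that add atoms: none
Why: Oxoammonium (TEMPO) oxidation of a primary alcohol stops at the aldehyde in dry CH2Cl2 and leaves the silyl ether untouched.

Step 3
Reactants: 3 8-[(tert-butyldiphenylsilyl)oxy]octanal; 4 1-(triphenylphosphoranylidene)propan-2-one
Product: 5 (3E)-11-[(tert-butyldiphenylsilyl)oxy]undec-3-en-2-one
Conditions: 4 (1.3 equiv), CH2Cl2, 40 °C
Reagents that add atoms: none
Why: Wittig reaction of a ketone-stabilised ylide with an aliphatic aldehyde should give the (E)-enone selectively, as needed for face selection in step 4.

Step 4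
Reactants: 5 (3E)-11-[(tert-butyldiphenylsilyl)oxy]undec-3-en-2-one
Product: 6 (4R)-11-[(tert-butyldiphenylsilyl)oxy]-4-methylundecan-2-one
Conditions: MeMgBr (1.2 equiv, slow addition), CuBr·SMe2 (5 mol %), Josiphos SL-J001 (6 mol %, enantiomer per the assumption), t-BuOMe, −75 °C; then MeOH, aq. NH4Cl
Reagents that add atoms: methylmagnesium bromide, C[Mg]Br
Why: Copper-catalysed asymmetric conjugate addition of a Grignard reagent to a linear (E)-alk-3-en-2-one with a ferrocenyl diphosphine ligand; the ligand-bound methylcopper species selects one enone face and sets C7 of the target (C4 of 6) under catalyst control, while low temperature and slow addition suppress 1,2-addition.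

Step 5
Reactants: 6 (4R)-11-[(tert-butyldiphenylsilyl)oxy]-4-methylundecan-2-one
Product: 7 tert-butyl{[(8R)-8,10-dimethylundec-10-en-1-yl]oxy}diphenylsilane
Conditions: Ph3PCH3Br (1.5 equiv), KOt-Bu (1.4 equiv), THF, 0 °C to rt
Reagents that add atoms: methyltriphenylphosphonium bromide, C[P+](c1ccccc1)(c1ccccc1)c1ccccc1.[Br-]
Why: Wittig methylenation of a methyl ketone; the stereocentre is β to the carbonyl and cannot epimerise by enolisation.

Step 6
Reactants: 8 3-methylbut-3-en-1-yl acetate
Product: 9 3-hydroperoxy-3-methoxybutyl acetate (racemic)
Conditions: O3, CH2Cl2/MeOH (3:1), −78 °C; N2 purge; concentrate below 25 °C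
Reagents that add atoms: ozone, [O-][O+]=O; methanol, CO
Why: Ozonolysis by the Criegee mechanism splits the primary ozonide of a 1,1-disubstituted alkene into formaldehyde and the more substituted ketone oxide, which methanol traps as the α-methoxy hydroperoxide; the acetate is inert.

Step 7
Reactants: 9 3-hydroperoxy-3-methoxybutyl acetate
Product: 10 3-methoxy-3-[(triethylsilyl)peroxy]butyl acetate (racemic)
Conditions: Et3SiOTf (1.2 equiv), Et3N (2 equiv), CH2Cl2, 0 °C
Reagents that add atoms: triethylsilyl trifluoromethanesulfonate, CC[Si](CC)(CC)OS(=O)(=O)C(F)(F)F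
Why: O-Silylation of the hydroperoxide, the most acidic and least hindered hydroxyl-type site, in amine-buffered medium that should not ionise the ketal; the racemic centre is destroyed on ionisation in step 8.

Step 8
Reactants: 7 tert-butyl{[(8R)-8,10-dimethylundec-10-en-1-yl]oxy}diphenylsilane; 10 3-methoxy-3-[(triethylsilyl)peroxy]butyl acetate
Product: 11 2-[(3R,5R)-5-{(2R)-9-[(tert-butyldiphenylsilyl)oxy]-2-methylnonyl}-3,5-dimethyl-1,2-dioxolan-3-yl]ethyl acetate
Conditions: 10 (2.0 equiv), SnCl4 (1.0 M in CH2Cl2, 2.0 equiv), CH2Cl2, −78 °C; aq. NaHCO3 quench at −78 °C; SiO2 chromatography, then preparative HPLC on a cellulose tris(3,5-dimethylphenylcarbamate) phase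
Reagents that add atoms: none
Why: SnCl4 removes methoxide from 10 and leaves a carbenium ion at C3 stabilised by the triethylsilylperoxy oxygen. The CH2 terminus of 7 adds to it (C3–C4 bond), the charge moves to the tertiary C5, and the silyl-bearing peroxide oxygen then bonds to C5 and gives up its triethylsilyl group to methoxide. The closest known reaction type is the SnCl4-mediated [3+2] annulation of triethylsilyl peroxyketals with alkenes, which works best with 1,1-disubstituted alkenes such as 7. The single ring is closed stepwise by attack of oxygen on a trigonal cationic carbon to give a five-membered ring; counted against the former C4=C5 bond both alkene carbons lie in the ring (endo sense), but the π bond is already consumed, so no Baldwin-type restriction applies. C3 is created in the C–C bond-forming step on a planar, achiral cation and C5 in the ring closure on a planar tertiary cation; C7 is four bonds from C3 and the methyl and acetoxyethyl groups on C3 differ little in size, so no element of the substrate controls either centre and the four C3/C5 combinations are expected in comparable amounts. The required isomer is therefore taken by separation: silica chromatography should remove the two isomers with cis ring methyls, and chiral-phase HPLC should part 11 from the trans isomer in which both ring centres are inverted, the two being quasi-enantiomeric at the ring. C7 keeps its configuration because hydride migration from C6 would give a less stable secondary cation and capture of the C5 cation by the neighbouring oxygen is intramolecular and fast. The selectivities the step does need, attack through CH2 and no reaction elsewhere, are secured by the 1,1-disubstitution of 7 (tertiary cation), by the absence of any other π-nucleophile, and by the silyl ether and acetate, which tolerate the Lewis acid at −78 °C.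

Step 9
Reactants: 11 2-[(3R,5R)-5-{(2R)-9-[(tert-butyldiphenylsilyl)oxy]-2-methylnonyl}-3,5-dimethyl-1,2-dioxolan-3-yl]ethyl acetate
Product: 12 2-[(3R,5R)-5-{(2R)-9-[(tert-butyldiphenylsilyl)oxy]-2-methylnonyl}-3,5-dimethyl-1,2-dioxolan-3-yl]ethan-1-ol
Conditions: K2CO3 (0.3 equiv), MeOH, 0 °C to rt
Reagents that add atoms: none
Why: Base-catalysed transesterification of a primary acetate; the ring carbons carry no hydrogen and no carbonyl is yet β to the peroxide, so the dioxolane cannot fragment.

Step 10
Reactants: 12 2-[(3R,5R)-5-{(2R)-9-[(tert-butyldiphenylsilyl)oxy]-2-methylnonyl}-3,5-dimethyl-1,2-dioxolan-3-yl]ethan-1-ol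
Product: 14 2-[(3S,5R)-5-{(2R)-9-[(tert-butyldiphenylsilyl)oxy]-2-methylnonyl}-3,5-dimethyl-1,2-dioxolan-3-yl]acetic acid, via dioxolanylacetaldehyde 13 (not isolated)
Conditions: TEMPO (20 mol %), PhI(OAc)2 (2.5 equiv), CH2Cl2/H2O (2:1), rt
Reagents that add atoms: water, O
Why: Oxoammonium oxidation in the presence of water takes the primary alcohol through the aldehyde hydrate to the acid in one flask; the weakly acidic medium avoids β-elimination of the β-peroxy aldehyde, and dialkyl peroxides and silyl ethers are inert to the oxidant. The C3 descriptor changes from R to S only because the oxidised arm gains priority; no bond at C3 is touched.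

Step 11
Reactants: 14 2-[(3S,5R)-5-{(2R)-9-[(tert-butyldiphenylsilyl)oxy]-2-methylnonyl}-3,5-dimethyl-1,2-dioxolan-3-yl]acetic acid
Product: 15 methyl 2-[(3S,5R)-5-{(2R)-9-[(tert-butyldiphenylsilyl)oxy]-2-methylnonyl}-3,5-dimethyl-1,2-dioxolan-3-yl]acetate
Conditions: Me3SiCHN2 (2 M in hexanes, 1.5 equiv), toluene/MeOH (4:1), 0 °C
Reagents that add atoms: (trimethylsilyl)diazomethane, C[Si](C)(C)C=[N+]=[N-]
Why: Methyl ester formation by O-alkylation of the carboxylate with diazomethane released in situ, under neutral conditions; the ester masks the acid during the fluoride and phosphonate-anion steps.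

Step 12
Reactants: 15 methyl 2-[(3S,5R)-5-{(2R)-9-[(tert-butyldiphenylsilyl)oxy]-2-methylnonyl}-3,5-dimethyl-1,2-dioxolan-3-yl]acetate
Product: 16 methyl 2-[(3S,5R)-5-[(2R)-9-hydroxy-2-methylnonyl]-3,5-dimethyl-1,2-dioxolan-3-yl]acetate
Conditions: Bu4NF (2 equiv), AcOH (2 equiv), THF, rt
Reagents that add atoms: none
Why: Fluoride-induced cleavage of the silyl ether; buffering with acetic acid keeps the medium too weakly basic to enolise the β-peroxy ester.

Step 13
Reactants: 16 methyl 2-[(3S,5R)-5-[(2R)-9-hydroxy-2-methylnonyl]-3,5-dimethyl-1,2-dioxolan-3-yl]acetate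
Product: 17 methyl 2-[(3S,5R)-3,5-dimethyl-5-[(2R)-2-methyl-9-oxononyl]-1,2-dioxolan-3-yl]acetate
Conditions: Dess–Martin periodinane (1.3 equiv), CH2Cl2, 0 °C to rt
Reagents that add atoms: none
Why: Dess–Martin oxidation of a primary alcohol to the aldehyde under near-neutral, non-reducing conditions that leave peroxide and ester alone.

Step 14
Reactants: 17 methyl 2-[(3S,5R)-3,5-dimethyl-5-[(2R)-2-methyl-9-oxononyl]-1,2-dioxolan-3-yl]acetate; 18 diethyl [(2E)-3-phenylprop-2-en-1-yl]phosphonate
Product: 19 methyl 2-[(3S,5R)-3,5-dimethyl-5-[(2R,9E,11E)-2-methyl-12-phenyldodeca-9,11-dien-1-yl]-1,2-dioxolan-3-yl]acetate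
Conditions: 18 (1.5 equiv), NaN(SiMe3)2 (1.4 equiv), THF, −78 °C; then 17, −78 to 0 °C
Reagents that add atoms: none
Why: Horner–Wadsworth–Emmons olefination with a semi-stabilised allylic phosphonate anion; attack through the carbon α to phosphorus and elimination of diethyl phosphate should give the new C14=C15 bond mainly E, and the styryl bond keeps its E geometry. The phosphonate is kept in excess over base so that no free amide base meets the ester.

Step 15
Reactants: 19 methyl 2-[(3S,5R)-3,5-dimethyl-5-[(2R,9E,11E)-2-methyl-12-phenyldodeca-9,11-dien-1-yl]-1,2-dioxolan-3-yl]acetate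
Product: 20 2-[(3S,5R)-3,5-dimethyl-5-[(2R,9E,11E)-2-methyl-12-phenyldodeca-9,11-dien-1-yl]-1,2-dioxolan-3-yl]acetic acid
Conditions: LiOH·H2O (3 equiv), THF/H2O (3:1), 0 °C to rt, dark; then 1 M HCl to pH 3–4
Reagents that add atoms: lithium hydroxide, [Li+].[OH-]
Why: Saponification by acyl–oxygen cleavage at low temperature; the peroxide carbons carry no hydrogen, so Kornblum–DeLaMare fragmentation is impossible, and the carboxylate once formed no longer enolises.

## Compound list

1 | octane-1,8-diol | OCCCCCCCCO | starting material
2 | 8-[(tert-butyldiphenylsilyl)oxy]octan-1-ol | OCCCCCCCCO[Si](c1ccccc1)(c1ccccc1)C(C)(C)C | intermediate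
3 | 8-[(tert-butyldiphenylsilyl)oxy]octanal | O=CCCCCCCCO[Si](c1ccccc1)(c1ccccc1)C(C)(C)C | intermediate
4 | 1-(triphenylphosphoranylidene)propan-2-one | CC(=O)C=P(c1ccccc1)(c1ccccc1)c1ccccc1 | starting material
5 | (3E)-11-[(tert-butyldiphenylsilyl)oxy]undec-3-en-2-one | CC(=O)/C=C/CCCCCCCO[Si](c1ccccc1)(c1ccccc1)C(C)(C)C | intermediate
6 | (4R)-11-[(tert-butyldiphenylsilyl)oxy]-4-methylundecan-2-one | C[C@H](CCCCCCCO[Si](c1ccccc1)(c1ccccc1)C(C)(C)C)CC(C)=O | intermediate
7 | tert-butyl{[(8R)-8,10-dimethylundec-10-en-1-yl]oxy}diphenylsilane | C[C@H](CCCCCCCO[Si](c1ccccc1)(c1ccccc1)C(C)(C)C)CC(C)=C | intermediate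
8 | 3-methylbut-3-en-1-yl acetate | CC(=C)CCOC(C)=O | starting material
9 | 3-hydroperoxy-3-methoxybutyl acetate (racemic) | CC(OC)(OO)CCOC(C)=O | intermediate
10 | 3-methoxy-3-[(triethylsilyl)peroxy]butyl acetate (racemic) | CC(OC)(OO[Si](CC)(CC)CC)CCOC(C)=O | intermediate
11 | 2-[(3R,5R)-5-{(2R)-9-[(tert-butyldiphenylsilyl)oxy]-2-methylnonyl}-3,5-dimethyl-1,2-dioxolan-3-yl]ethyl acetate | C[C@H](CCCCCCCO[Si](c1ccccc1)(c1ccccc1)C(C)(C)C)C[C@]1(C)C[C@@](C)(CCOC(C)=O)OO1 | intermediate
12 | 2-[(3R,5R)-5-{(2R)-9-[(tert-butyldiphenylsilyl)oxy]-2-methylnonyl}-3,5-dimethyl-1,2-dioxolan-3-yl]ethan-1-ol | C[C@H](CCCCCCCO[Si](c1ccccc1)(c1ccccc1)C(C)(C)C)C[C@]1(C)C[C@@](C)(CCO)OO1 | intermediate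
13 | 2-[(3S,5R)-5-{(2R)-9-[(tert-butyldiphenylsilyl)oxy]-2-methylnonyl}-3,5-dimethyl-1,2-dioxolan-3-yl]acetaldehyde | C[C@H](CCCCCCCO[Si](c1ccccc1)(c1ccccc1)C(C)(C)C)C[C@]1(C)C[C@@](C)(CC=O)OO1 | intermediate (not isolated)
14 | 2-[(3S,5R)-5-{(2R)-9-[(tert-butyldiphenylsilyl)oxy]-2-methylnonyl}-3,5-dimethyl-1,2-dioxolan-3-yl]acetic acid | C[C@H](CCCCCCCO[Si](c1ccccc1)(c1ccccc1)C(C)(C)C)C[C@]1(C)C[C@@](C)(CC(=O)O)OO1 | intermediate
15 | methyl 2-[(3S,5R)-5-{(2R)-9-[(tert-butyldiphenylsilyl)oxy]-2-methylnonyl}-3,5-dimethyl-1,2-dioxolan-3-yl]acetate | C[C@H](CCCCCCCO[Si](c1ccccc1)(c1ccccc1)C(C)(C)C)C[C@]1(C)C[C@@](C)(CC(=O)OC)OO1 | intermediate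
16 | methyl 2-[(3S,5R)-5-[(2R)-9-hydroxy-2-methylnonyl]-3,5-dimethyl-1,2-dioxolan-3-yl]acetate | C[C@H](CCCCCCCO)C[C@]1(C)C[C@@](C)(CC(=O)OC)OO1 | intermediate
17 | methyl 2-[(3S,5R)-3,5-dimethyl-5-[(2R)-2-methyl-9-oxononyl]-1,2-dioxolan-3-yl]acetate | C[C@H](CCCCCCC=O)C[C@]1(C)C[C@@](C)(CC(=O)OC)OO1 | intermediate
18 | diethyl [(2E)-3-phenylprop-2-en-1-yl]phosphonate | CCOP(=O)(C/C=C/c1ccccc1)OCC | starting material
19 | methyl 2-[(3S,5R)-3,5-dimethyl-5-[(2R,9E,11E)-2-methyl-12-phenyldodeca-9,11-dien-1-yl]-1,2-dioxolan-3-yl]acetate | C[C@H](CCCCCC/C=C/C=C/c1ccccc1)C[C@]1(C)C[C@@](C)(CC(=O)OC)OO1 | intermediate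
20 | 2-[(3S,5R)-3,5-dimethyl-5-[(2R,9E,11E)-2-methyl-12-phenyldodeca-9,11-dien-1-yl]-1,2-dioxolan-3-yl]acetic acid | C[C@H](CCCCCC/C=C/C=C/c1ccccc1)C[C@]1(C)C[C@@](C)(CC(=O)O)OO1 | target

## Step count and least certain steps

Total step count: 15. Longest linear sequence: 13 steps (steps 1–5 and 8–15); the peroxide fragment (steps 6–7) joins at step 8.

**Step 8 (key step).**
- What may go wrong: there is no facial control at either new centre, so at best about a quarter of the annulated material should be 11. The cis-dimethyl isomers should separate on silica, but the two trans isomers differ only in how the ring relates to the remote C7 and may resist separation even on a chiral phase. Their assignment also needs a crystalline derivative or comparison of the final acid with the natural product. Loss of a proton from the C5 cation is a lesser competing process.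
- Fallback (covalent separation at the acid stage): the trans-dimethyl fraction from silica is carried unresolved through steps 9 and 10, so the fallback sets out from acid 14, accompanied by its isomer with both ring centres inverted. Coupling with (4S)-4-benzyl-1,3-oxazolidin-2-one (DCC, DMAP, CH2Cl2) should give (4S)-4-benzyl-3-{[(3S,5R)-5-{(2R)-9-[(tert-butyldiphenylsilyl)oxy]-2-methylnonyl}-3,5-dimethyl-1,2-dioxolan-3-yl]acetyl}-1,3-oxazolidin-2-one F1 and (4S)-4-benzyl-3-{[(3R,5S)-5-{(2R)-9-[(tert-butyldiphenylsilyl)oxy]-2-methylnonyl}-3,5-dimethyl-1,2-dioxolan-3-yl]acetyl}-1,3-oxazolidin-2-one F2. A rigid stereocentre now sits four bonds from C3, so these should separate on silica or by crystallisation, and a crystal structure of either would settle the assignment. Cleavage of F1 with LiOH/H2O2 (THF/H2O, 0 °C) returns 14 as a single isomer, and the route resumes at step 11.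

**Step 4.**
- What may go wrong: competing 1,2-addition of the Grignard reagent, and incomplete or wrong-sense face selection by the catalyst on this long-chain methyl ketone. Either would carry a C7 epimer into the already difficult separation of step 8.
- Fallback (auxiliary control): it sets out from aldehyde 3 and comes back at ketone 6, bypassing 5. Horner–Wadsworth–Emmons reaction of 3 with diethyl {2-oxo-2-[(4S)-2-oxo-4-phenyl-1,3-oxazolidin-3-yl]ethyl}phosphonate (LiCl, i-Pr2NEt, MeCN) gives (4S)-3-{(2E)-10-[(tert-butyldiphenylsilyl)oxy]dec-2-enoyl}-4-phenyl-1,3-oxazolidin-2-one F3. Addition of MeMgBr/CuBr·SMe2 (THF/Me2S, −40 °C) to the magnesium-chelated s-cis enoyl imide, from the face opposite the phenyl group, gives (4S)-3-{(3R)-10-[(tert-butyldiphenylsilyl)oxy]-3-methyldecanoyl}-4-phenyl-1,3-oxazolidin-2-one F4; a minor diastereomer can be removed at this stage. Aminolysis with MeONHMe·HCl/AlMe3 gives (3R)-10-[(tert-butyldiphenylsilyl)oxy]-N-methoxy-N,3-dimethyldecanamide F5 and frees the auxiliary. MeMgBr (THF, 0 °C) then gives 6.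

**Step 14.**
- What may go wrong: incomplete E selectivity at the new C14=C15 bond, or attack of the ambident cinnamyl anion through its γ-carbon, giving diene isomers that are hard to remove. Deprotonation of the β-peroxy ester by excess base is a lesser danger.
- Fallback (the diene in two E-selective stages, with C16=C17 formed last): it sets out from aldehyde 17 and comes back at ester 19. Wittig reaction of 17 with the stabilised ylide Ph3P=CHCHO (toluene, 80 °C, no added base) gives methyl 2-[(3S,5R)-3,5-dimethyl-5-[(2R,9E)-2-methyl-11-oxoundec-9-en-1-yl]-1,2-dioxolan-3-yl]acetate F6, which can be purified as the E-enal. Horner–Wadsworth–Emmons reaction of F6 with diethyl benzylphosphonate/NaN(SiMe3)2 (THF, −78 to 0 °C), whose anion is not ambident, gives 19.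

**Step 15.**
- What may go wrong: hydroxide may deprotonate C2 of the ester and expel the C3 peroxide oxygen (retro-oxa-Michael), which opens the ring or, on re-closure, epimerises C3. The diene can also isomerise during acidification.
- Fallback (an end game without any ester): it sets out from acid 14 and comes back at target 20. Desilylation of 14 (Bu4NF, THF) gives 2-[(3S,5R)-5-[(2R)-9-hydroxy-2-methylnonyl]-3,5-dimethyl-1,2-dioxolan-3-yl]acetic acid F7. Dess–Martin oxidation gives 2-[(3S,5R)-3,5-dimethyl-5-[(2R)-2-methyl-9-oxononyl]-1,2-dioxolan-3-yl]acetic acid F8. Olefination of F8 with the anion of 18 (2.5 equiv; the first equivalent forms the carboxylate, whose α-hydrogens are no longer acidic) gives 20 directly after mild acidification.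

## Further compounds

F1 | step 8 | (4S)-4-benzyl-3-{[(3S,5R)-5-{(2R)-9-[(tert-butyldiphenylsilyl)oxy]-2-methylnonyl}-3,5-dimethyl-1,2-dioxolan-3-yl]acetyl}-1,3-oxazolidin-2-one | C[C@H](CCCCCCCO[Si](c1ccccc1)(c1ccccc1)C(C)(C)C)C[C@]1(C)C[C@@](C)(CC(=O)N2[C@@H](Cc3ccccc3)COC2=O)OO1
F2 | step 8 | (4S)-4-benzyl-3-{[(3R,5S)-5-{(2R)-9-[(tert-butyldiphenylsilyl)oxy]-2-methylnonyl}-3,5-dimethyl-1,2-dioxolan-3-yl]acetyl}-1,3-oxazolidin-2-one | C[C@H](CCCCCCCO[Si](c1ccccc1)(c1ccccc1)C(C)(C)C)C[C@@]1(C)C[C@](C)(CC(=O)N2[C@@H](Cc3ccccc3)COC2=O)OO1
F3 | step 4 | (4S)-3-{(2E)-10-[(tert-butyldiphenylsilyl)oxy]dec-2-enoyl}-4-phenyl-1,3-oxazolidin-2-one | O=C(/C=C/CCCCCCCO[Si](c1ccccc1)(c1ccccc1)C(C)(C)C)N1[C@@H](c2ccccc2)COC1=O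
F4 | step 4 | (4S)-3-{(3R)-10-[(tert-butyldiphenylsilyl)oxy]-3-methyldecanoyl}-4-phenyl-1,3-oxazolidin-2-one | C[C@H](CCCCCCCO[Si](c1ccccc1)(c1ccccc1)C(C)(C)C)CC(=O)N1[C@@H](c2ccccc2)COC1=O
F5 | step 4 | (3R)-10-[(tert-butyldiphenylsilyl)oxy]-N-methoxy-N,3-dimethyldecanamide | C[C@H](CCCCCCCO[Si](c1ccccc1)(c1ccccc1)C(C)(C)C)CC(=O)N(C)OC
F6 | step 14 | methyl 2-[(3S,5R)-3,5-dimethyl-5-[(2R,9E)-2-methyl-11-oxoundec-9-en-1-yl]-1,2-dioxolan-3-yl]acetate | C[C@H](CCCCCC/C=C/C=O)C[C@]1(C)C[C@@](C)(CC(=O)OC)OO1
F7 | step 15 | 2-[(3S,5R)-5-[(2R)-9-hydroxy-2-methylnonyl]-3,5-dimethyl-1,2-dioxolan-3-yl]acetic acid | C[C@H](CCCCCCCO)C[C@]1(C)C[C@@](C)(CC(=O)O)OO1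
F8 | step 15 | 2-[(3S,5R)-3,5-dimethyl-5-[(2R)-2-methyl-9-oxononyl]-1,2-dioxolan-3-yl]acetic acid | C[C@H](CCCCCCC=O)C[C@]1(C)C[C@@](C)(CC(=O)O)OO1
A1 | alternative 1 | methyl 2-[(3S,5R)-5-{(2R)-9-[(tert-butyldiphenylsilyl)oxy]-2-methylnonyl}-5-(iodomethyl)-3-methyl-1,2-dioxolan-3-yl]acetate | C[C@H](CCCCCCCO[Si](c1ccccc1)(c1ccccc1)C(C)(C)C)C[C@]1(CI)C[C@@](C)(CC(=O)OC)OO1
A2 | alternative 1 | methyl (3S,7R)-14-[(tert-butyldiphenylsilyl)oxy]-3-hydroperoxy-3,7-dimethyl-5-methylidenetetradecanoate | C[C@H](CCCCCCCO[Si](c1ccccc1)(c1ccccc1)C(C)(C)C)CC(=C)C[C@@](C)(CC(=O)OC)OO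
A3 | alternative 2 | (3S,5R)-5-{(2R)-9-[(tert-butyldiphenylsilyl)oxy]-2-methylnonyl}-3-ethenyl-3,5-dimethyl-1,2-dioxolane | C[C@H](CCCCCCCO[Si](c1ccccc1)(c1ccccc1)C(C)(C)C)C[C@]1(C)C[C@@](C)(C=C)OO1
A4 | alternative 2 | tert-butyl{[(8R)-9-(2-ethenyl-1,2-dimethylcyclopropyl)-8-methylnonyl]oxy}diphenylsilane (mixture of cyclopropane stereoisomers) | C[C@H](CCCCCCCO[Si](c1ccccc1)(c1ccccc1)C(C)(C)C)CC1(C)CC1(C)C=C
A5 | alternative 3 | 2-[(3R,5R)-5-{(2R)-9-[(tert-butyldiphenylsilyl)oxy]-2-methylnonyl}-3,5-dimethyl-1,2-dioxolan-3-yl]ethan-1-ol (identical with 12) | C[C@H](CCCCCCCO[Si](c1ccccc1)(c1ccccc1)C(C)(C)C)C[C@]1(C)C[C@@](C)(CCO)OO1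
A6 | alternative 3 | tert-butyl({(8R,10R)-10-hydroperoxy-8,10-dimethyl-11-[(2S)-2-methyloxetan-2-yl]undecyl}oxy)diphenylsilane | C[C@H](CCCCCCCO[Si](c1ccccc1)(c1ccccc1)C(C)(C)C)C[C@@](C)(OO)C[C@]1(C)CCO1
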